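Remark on the chemistry (assumption): 1 and 8 are treated as purchasable, and the target has no stereocentre, so no configuration has to be set. The substitution pattern of 7 was checked atom by atom against 10, 12 and 16 and needs no correction. Two refinements of the precursor design are adopted. The nucleophile is used as the preformed, dried dicesium salt 9, because any O–H or water would protonate the aryl anion before bromine transfer. Silyl triflate 7 is used in excess and added slowly, because each productive event releases bromide that can itself consume aryne.

## Structural features

The target is a linear triaryl bis-ether. The central benzene ring (ring B) carries two aryloxy groups para to each other, two hydroxyls para to each other and two bromines para to each other. Ring B is therefore a hexasubstituted, centrosymmetric 2,5-dibromo-3,6-bis(aryloxy)hydroquinone. The outer rings (A and C) are identical 2,3,5-tribromo-4-hydroxyphenyl groups: counted from the ether carbon C1, C2 and C3 carry bromine, C4 the hydroxyl, C5 bromine and C6 hydrogen. There is no stereocentre, and the ether axes are not expected to give separable rotamers, so the problem is one of regiochemistry and functional-group tolerance. The fragile parts are the electron-rich hydroquinone of ring B (oxidised to the quinone by air or any halogenating agent), four free phenols, and eight aryl C–Br bonds that exclude reductive, halogen–metal-exchange or palladium-mediated steps late in the route. The real difficulty is twofold. Each ether oxygen is flanked by ortho substituents on both rings, which makes classical ether couplings poor. The C2 bromine of rings A and C sits ortho to the ether oxygen but meta to the hydroxyl, where electrophilic bromination has no directing help. The key step exploits the run O–C1, Br–C2, Br–C3 with H at C6 on rings A and C: an aryne across C1–C2 that already bears the C3 bromine can take up the ring B oxygen at C1 and a bromine at C2 in one operation. Ring B enters at the quinone oxidation level, where the two oxygens that become ether links are the enolate oxygens of a bromanilate.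

## Logic of the disconnections

16 ⇒ 14 (through 15). The C5–Br bonds of rings A and C are cut. These are the only bromines ortho to a free hydroxyl with the para position blocked, so electrophilic bromination can place them without ambiguity. The gain is two fewer bromines and a substrate whose remaining outer-ring bromines are contiguous. The demand is that the brominating agent will also oxidise ring B, so the forward step must pass through 15 and end with a reduction.

14 ⇒ 13. The two O–CH3 bonds on rings A and C are restored. The C4 oxygens must be inert to strong base, fluoride and an aryl anion earlier on, and a methyl ether is the smallest group that is. The demand is a Lewis-acid cleavage that leaves the diaryl ethers and C–Br bonds alone, which requires ring B to be a hydroquinone and not a quinone at that point.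

13 ⇒ 12. No skeletal bond is cut; the two ring B O–H bonds are removed by going to the quinone. This turns ring B into the oxidation level of a purchasable building block and makes its ether oxygens recognisable as enolate oxygens. The demand is a mild two-electron reduction that does not touch C–Br.

12 ⇒ 7 + 9 (through 10 and 11). On each outer ring the O–C1 ether bond and the adjacent C2–Br bond are cut together, four bonds in all. Cutting here removes the hindered ether linkage and the awkwardly placed bromine at once and reduces 12 to a symmetrical dianion and two equivalents of one aryne precursor. The demand is strict regiocontrol of oxygen attack on 10 at the carbon remote from bromine, and capture of the resulting aryl anion by a bromine donor faster than any other fate.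

9 ⇒ 8. Only the two O–Cs ionic bonds are undone. The salt is prepared separately so that the key step runs free of acidic protons. The demand is thorough drying.

7 ⇒ 5 (through 6). The O–S bond of the triflate and the O–C bond of the carbamate are exchanged. The carbamate is the group that directed silicon into place and has done its work. The demand is a cleavage mild enough to keep the aryl–silicon bond beside a phenoxide.

5 ⇒ 2 (through 4 and 3). The C2–Si bond is cut. C2 lies between the carbamate oxygen and the C3 bromine and is the most acidic ring position, so deprotonation can deliver silicon there. The demand is a base that does not exchange the bromine, and trapping fast enough that the lithiated bromoarene does not lose bromide.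

2 ⇒ 1. The carbamate O–C(=O) bond is cut, leading back to the purchasable phenol that already has the bromine and methoxy group in the right relation.

## Other disconnections considered

Alternative 1: Each outer ring is cut at C1–C6 and C2–C3, so that rings A and C arise by cycloaddition. In the forward sense the bis(2-aryloxyacrylate) A1 would react thermally with two molecules of the siloxydiene A2, and mild acid would release the bis-ketone A3. In its favour, the ether C–O bonds to the crowded ring B oxygens exist as enol ethers before the outer rings are built, so no coupling at a di-ortho-substituted aryl carbon is needed. The para relation of the ring A/C oxygens follows from the usual orientation of a 2-siloxydiene, no organometallic reagent comes near a C–Br bond, and every operation is of a known type. On that last point it is better than the chosen plan. Against it, a captodative acrylate on a hindered ring is a sluggish dienophile and two cycloadditions are required. A3 then needs ester hydrolysis, dehydrogenation and decarboxylative aromatisation on both rings, and all six outer-ring bromines are still missing. Bromination alpha to the ketone can supply C3 and C5, but the bromine at C2 would have to enter meta to the phenol on a deactivated ring and stop after one substitution. Structurally, the chosen plan forms O–C1 and C2–Br together and leaves only the easy ortho-to-hydroxyl bromination, whereas A3 leaves the hardest bromine for last. Mechanistically the alternative is the more predictable of the two. In step count it is clearly longer.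

Alternative 2: The two C–OH bonds of ring B are cut, and behind them the two ether bonds on the ring B side. Forward, a double nucleophilic aromatic substitution of the difluorodialdehyde A5 by the phenol A4 would give dialdehyde A6. A peracid would then convert both formyl groups into formates by aryl migration, and hydrolysis would give the hydroquinone A7. In its favour, the formyl groups serve twice, first as activators for the ether formation and then as latent hydroxyls. All reactions are of known type, and all six outer-ring bromines are in place before the coupling, so no late bromination of rings A and C is needed. On both of these points it is better than the chosen plan. In convergence and use of symmetry it is equal. Against it, A4 is a crowded and weakly nucleophilic phenoxide, and its own synthesis has to solve the same problem of a bromine ortho to oxygen and meta to the other oxygen, so the difficulty is moved into a fragment and not removed. Aryl migration in A6 has to compete with hydride migration on a ring that still carries a second formyl group. A7 lacks both ring B bromines, which must be added through the quinone before reduction and demethylation. Overall the step count would be about equal to or somewhat above that of the chosen plan, with lower mechanistic risk but more linear fragment work.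

Alternative 3: Ring B itself is cut, at the bond between a former ketene carbon and an aryloxy-bearing alkene carbon. Forward, an alkenyl nucleophile would add to the more electrophilic carbonyl of cyclobutenedione A8 to give the hydroxycyclobutenone A9. Heating would open the four-membered ring to a vinylketene with the hydroxyl rotating outward, and 6π electrocyclisation and tautomerisation would give the hydroquinone A10. In its favour, the para arrangement of hydroxyls and of aryloxy groups on ring B follows unambiguously from the rearrangement. Both aryloxy groups are introduced on small unhindered fragments, and the rearrangement type is well established. In certainty of the ring B pattern it is the equal of the chosen plan, which inherits the pattern from 8, and in precedent it is better. Against it, A10 carries none of the eight bromines. Ring B could be dibrominated through its quinone and the outer rings brominated ortho to the phenol after demethylation, but the C2 bromine meets the same obstacle as in alternative 1. A9 is also an acid-sensitive vinylogous ester and aryl vinyl ether. The chosen plan buys ring B with its bromines and oxygens in place, so the alternative spends several steps making a ring that is commercially available and ends with a harder bromination problem and a longer sequence.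

Key step: step 5

## Route

Step 1
Reactants: 1 3-bromo-4-methoxyphenol
Product: 2 3-bromo-4-methoxyphenyl N-isopropylcarbamate
Conditions: i-PrNCO (1.2 equiv), Et3N (0.2 equiv), CH2Cl2, rt
Reagents that add atoms: isopropyl isocyanate, CC(C)N=C=O
Why: Base-catalysed addition of a phenol to an isocyanate (carbamoylation); the secondary carbamate is chosen because it directs ortho-metalation after N-silylation and can later be removed under mild E1cB conditions that spare C–Br and C–Si.

Step 2
Reactants: 2 3-bromo-4-methoxyphenyl N-isopropylcarbamate
Product: 5 3-bromo-4-methoxy-2-(trimethylsilyl)phenyl N-isopropylcarbamate, via N-silyl carbamate 3 (not isolated), via doubly silylated carbamate 4 (not isolated)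
Conditions: TBSOTf (1.05 equiv), TMEDA (1.1 equiv), Et2O, 0 °C to rt; then Me3SiCl (3 equiv), LiN(i-Pr)2 (2.3 equiv), THF, −78 °C; then aq. NaHSO4, rt
Reagents that add atoms: chlorotrimethylsilane, C[Si](C)(C)Cl; tert-butyldimethylsilyl trifluoromethanesulfonate, CC(C)(C)[Si](C)(C)OS(=O)(=O)C(F)(F)F (its atoms are kept only in 3 and 4)
Why: Carbamate-directed ortho-metalation with in situ silyl chloride quench; C2–H is flanked by the carbamate oxygen and bromine and is the most acidic site, the lithium amide does not exchange bromine, and silyl chloride already present captures the C2 anion before it can lose lithium bromide or let the halogen migrate; the N-silyl group falls off in the acidic work-up.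

Step 3
Reactants: 5 3-bromo-4-methoxy-2-(trimethylsilyl)phenyl N-isopropylcarbamate
Product: 7 3-bromo-4-methoxy-2-(trimethylsilyl)phenyl trifluoromethanesulfonate, via silylphenol 6 (not isolated)
Conditions: Et2NH (1.5 equiv), DBU (1.5 equiv), MeCN, 40 °C; then PhNTf2 (1.5 equiv), rt
Reagents that add atoms: N-phenylbis(trifluoromethanesulfonimide), O=S(=O)(N(c1ccccc1)S(=O)(=O)C(F)(F)F)C(F)(F)F
Why: E1cB cleavage of the N–H carbamate (the expelled isocyanate is scavenged by the amine) gives the phenoxide of 6, which is triflated in the same flask by the mild triflyl donor; no acid or strong nucleophile is present that could cleave the aryl–silicon bond.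

Step 4
Reactants: 8 bromanilic acid (2,5-dibromo-3,6-dihydroxy-1,4-benzoquinone)
Product: 9 dicesium bromanilate (dicesium 2,5-dibromo-3,6-dioxocyclohexa-1,4-diene-1,4-diolate, Cs2C6Br2O4)
Conditions: CsOH·H2O (2.0 equiv), MeOH/H2O, rt; evaporation, toluene azeotrope, 100 °C under vacuum
Reagents that add atoms: cesium hydroxide monohydrate, O.[Cs+].[OH-]
Why: Simple neutralisation of a strongly acidic vinylogous carboxylic acid; isolating and drying the salt removes every proton source from the key step.

Step 5
Reactants: 7 3-bromo-4-methoxy-2-(trimethylsilyl)phenyl trifluoromethanesulfonate (2.6 equiv); 9 dicesium bromanilate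
Product: 12 2,5-dibromo-3,6-bis(2,3-dibromo-4-methoxyphenoxy)-1,4-benzoquinone, via 3-bromo-4-methoxybenzyne 10 (not isolated), via cesium monoether salt 11 (not isolated)
Conditions: CsF (2.9 equiv), 18-crown-6 (5 equiv), BrCCl2CCl2Br (6 equiv), THF, 0 °C, 7 added over 4 h
Reagents that add atoms: 1,2-dibromo-1,1,2,2-tetrachloroethane, ClC(Cl)(Br)C(Cl)(Cl)Br
Why: Proposed new method: fluoride attacks silicon of 7 and triflate leaves, giving aryne 10, whose C1≡C2 bond is polarised by the inductively withdrawing C3–Br so that C1, remote from bromine, is the electrophilic terminus; an oxygen of the crown-separated bromanilate 9 adds there, the para methoxy group acting in the same sense, and the negative charge develops at C2 beside bromine. This aryl anion attacks a bromine atom of BrCCl2CCl2Br (halophilic substitution releasing bromide and tetrachloroethene), so each O–C1 ether bond is formed together with its neighbouring C2–Br bond; the monoether 11 still carries one oxyanion and repeats the sequence to give 12, four new bonds in all. The closest known reaction types are three-component couplings of silyl-triflate-derived arynes with a nucleophile and an electrophile, and the distal-selective addition of nucleophiles to 3-haloarynes; what is new is a vinylogous carboxylate as the oxygen nucleophile and the interception of an ortho-bromoaryl anion by a bromine donor. No ring is closed and no stereocentre is formed. The step needs oxygen attack at C1 only, which the C3 bromine and the C4 methoxy group jointly secure, and it needs bromine transfer to outrun loss of bromide from the ortho-bromoaryl anion, addition to a quinone carbonyl and proton abstraction; the sixfold excess of bromine donor, a solvent without acidic C–H bonds, 0 °C and a low stationary concentration of 10 are chosen for that. Bromanilate should not be oxidised by the bromine donor because its charge is delocalised and both of its carbon positions are already brominated, and during the first addition the still anionic half of ring B is a poor acceptor for the aryl anion.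

Step 6
Reactants: 12 2,5-dibromo-3,6-bis(2,3-dibromo-4-methoxyphenoxy)-1,4-benzoquinone
Product: 13 2,5-dibromo-3,6-bis(2,3-dibromo-4-methoxyphenoxy)benzene-1,4-diol
Conditions: Na2S2O4 (3 equiv), THF/H2O, rt, N2
Reagents that add atoms: none
Why: Dithionite reduction of a quinone to its hydroquinone; this removes the vinylogous aryl ester character of the ether linkages so that they become ordinary diaryl ethers, inert to the Lewis acid of the next step.

Step 7
Reactants: 13 2,5-dibromo-3,6-bis(2,3-dibromo-4-methoxyphenoxy)benzene-1,4-diol
Product: 14 2,5-dibromo-3,6-bis(2,3-dibromo-4-hydroxyphenoxy)benzene-1,4-diol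
Conditions: BBr3 (8 equiv), CH2Cl2, −78 °C to rt; then degassed H2O, 0 °C
Reagents that add atoms: none
Why: Lewis-acid cleavage of aryl methyl ethers (boron coordination, then bromide attack on the methyl group); diaryl ethers and aryl bromides are inert, and the excess reagent allows for the boron taken up by the ring B hydroxyls.

Step 8
Reactants: 14 2,5-dibromo-3,6-bis(2,3-dibromo-4-hydroxyphenoxy)benzene-1,4-diol
Product: 16 2,5-dibromo-3,6-bis(2,3,5-tribromo-4-hydroxyphenoxy)benzene-1,4-diol (target, CNP0163357.0), via octabromoquinone 15 (not isolated)
Conditions: Br2 (3.1 equiv), AcOH/CH2Cl2, 0 °C to rt; then aq. Na2S2O4, rt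
Reagents that add atoms: bromine, BrBr
Why: Electrophilic aromatic bromination ortho to the free hydroxyl of rings A and C, where C5 is the only open ortho position, the para position is blocked and C6 is meta to the hydroxyl; one further equivalent of bromine oxidises ring B to quinone 15, which keeps ring B out of the substitution chemistry, and the dithionite work-up returns the hydroquinone and destroys residual bromine.

## Compound list

1 | 3-bromo-4-methoxyphenol | COc1ccc(O)cc1Br | starting material
2 | 3-bromo-4-methoxyphenyl N-isopropylcarbamate | COc1ccc(OC(=O)NC(C)C)cc1Br | intermediate
3 | 3-bromo-4-methoxyphenyl N-(tert-butyldimethylsilyl)-N-isopropylcarbamate | COc1ccc(OC(=O)N(C(C)C)[Si](C)(C)C(C)(C)C)cc1Br | intermediate (not isolated)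
4 | 3-bromo-4-methoxy-2-(trimethylsilyl)phenyl N-(tert-butyldimethylsilyl)-N-isopropylcarbamate | COc1ccc(OC(=O)N(C(C)C)[Si](C)(C)C(C)(C)C)c([Si](C)(C)C)c1Br | intermediate (not isolated)
5 | 3-bromo-4-methoxy-2-(trimethylsilyl)phenyl N-isopropylcarbamate | COc1ccc(OC(=O)NC(C)C)c([Si](C)(C)C)c1Br | intermediate
6 | 3-bromo-4-methoxy-2-(trimethylsilyl)phenol (formed as its phenoxide) | COc1ccc(O)c([Si](C)(C)C)c1Br | intermediate (not isolated)
7 | 3-bromo-4-methoxy-2-(trimethylsilyl)phenyl trifluoromethanesulfonate | COc1ccc(OS(=O)(=O)C(F)(F)F)c([Si](C)(C)C)c1Br | intermediate
8 | bromanilic acid (2,5-dibromo-3,6-dihydroxy-1,4-benzoquinone) | O=C1C(Br)=C(O)C(=O)C(Br)=C1O | starting material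
9 | dicesium bromanilate (dicesium 2,5-dibromo-3,6-dioxocyclohexa-1,4-diene-1,4-diolate) | [Cs+].[Cs+].[O-]C1=C(Br)C(=O)C([O-])=C(Br)C1=O | intermediate
10 | 3-bromo-4-methoxybenzyne (3-bromo-4-methoxy-1,2-didehydrobenzene) | COC1=C(Br)C#CC=C1 | intermediate (not isolated)
11 | cesium 2,5-dibromo-4-(2,3-dibromo-4-methoxyphenoxy)-3,6-dioxocyclohexa-1,4-dien-1-olate | [Cs+].[O-]C1=C(Br)C(=O)C(Oc2ccc(OC)c(Br)c2Br)=C(Br)C1=O | intermediate (not isolated)
12 | 2,5-dibromo-3,6-bis(2,3-dibromo-4-methoxyphenoxy)-1,4-benzoquinone | O=C1C(Br)=C(Oc2ccc(OC)c(Br)c2Br)C(=O)C(Br)=C1Oc1ccc(OC)c(Br)c1Br | intermediate
13 | 2,5-dibromo-3,6-bis(2,3-dibromo-4-methoxyphenoxy)benzene-1,4-diol | Oc1c(Br)c(Oc2ccc(OC)c(Br)c2Br)c(O)c(Br)c1Oc1ccc(OC)c(Br)c1Br | intermediate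
14 | 2,5-dibromo-3,6-bis(2,3-dibromo-4-hydroxyphenoxy)benzene-1,4-diol | Oc1c(Br)c(Oc2ccc(O)c(Br)c2Br)c(O)c(Br)c1Oc1ccc(O)c(Br)c1Br | intermediate
15 | 2,5-dibromo-3,6-bis(2,3,5-tribromo-4-hydroxyphenoxy)-1,4-benzoquinone | O=C1C(Br)=C(Oc2cc(Br)c(O)c(Br)c2Br)C(=O)C(Br)=C1Oc1cc(Br)c(O)c(Br)c1Br | intermediate (not isolated)
16 | 2,5-dibromo-3,6-bis(2,3,5-tribromo-4-hydroxyphenoxy)benzene-1,4-diol | Oc1c(Br)cc(Oc2c(O)c(Br)c(Oc3cc(Br)c(O)c(Br)c3Br)c(O)c2Br)c(Br)c1Br | target

## Step count and least certain steps

Total step count: 8. Longest linear sequence: 7 (steps 1, 2, 3, 5, 6, 7, 8); step 4 is a one-step side branch.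

Step 5 (key step, proposed new method). Several processes can divert it:
- The ortho-bromoaryl anion may expel bromide before bromine transfer, generating a second aryne and oligomeric ethers.
- Bromide released by each productive event may add to 10 in competition with the weakly nucleophilic oxyanions of 9 and 11, so that aryne is consumed by dibromination.
- The aryl anion may be protonated by traces of moisture, giving ethers without the C2 bromine.
- In the second addition the aryl anion may close onto the neighbouring quinone carbonyl.
- Fluoride or the ether solvent may compete as nucleophiles for 10.

Fallback by known chemistry, leaving the route at 2 and rejoining it at 12: N-silylation of 2 as in step 2 gives 3. LiN(i-Pr)2 in THF at −78 °C lithiates C2, and BrCCl2CCl2Br added afterwards should give 2,3-dibromo-4-methoxyphenyl N-(tert-butyldimethylsilyl)-N-isopropylcarbamate F1. This loses the N-silyl group on aqueous NaHSO4 work-up to give 2,3-dibromo-4-methoxyphenyl N-isopropylcarbamate F2. Et2NH and DBU in MeCN at 40 °C then release 2,3-dibromo-4-methoxyphenol F3. Two equivalents of F3 with K2CO3 and purchased tetrabromo-1,4-benzoquinone (O=C1C(Br)=C(Br)C(=O)C(Br)=C1Br) in acetone at rt should give 12 by twofold addition–elimination, the second aryloxide entering para to the first as is usual for tetrahaloquinones. This sequence gives up the aryne; it is no longer than steps 2 to 5.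

Step 2. The C2-lithiated bromoarene may lose lithium bromide or let the bromine migrate before silicon arrives, and incomplete N-silylation would allow base-induced fragmentation of the carbamate. Fallback with intramolecular delivery of silicon, leaving the route at 1 and rejoining it at 7: silylation of 1 with hexamethyldisilazane gives (3-bromo-4-methoxyphenoxy)trimethylsilane F4. LiN(i-Pr)2 in THF at −78 °C deprotonates C2 between the silyloxy group and bromine, and a 1,3 shift of silicon from oxygen to carbon (retro-Brook rearrangement) gives the lithium phenoxide of 6. PhNTf2 added to the same flask then gives 7. The migrating silyl group is at hand the moment the anion forms, and the carbamate steps are avoided.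

Step 8. Attack of bromine at C1 of the 4-aryloxyphenol rings (para to the hydroxyl) may lead to oxidative cleavage of the ether links in competition with ortho bromination, and a further substitution at C6 is possible if excess reagent is present. Fallback that brominates before the phenols are freed, leaving the route at 12 and rejoining it at 16: Br2 with catalytic FeBr3 in CH2Cl2/AcOH should brominate 12 ortho to each methoxy group (para is blocked, and the quinone ring is inert to electrophiles), giving 2,5-dibromo-3,6-bis(2,3,5-tribromo-4-methoxyphenoxy)-1,4-benzoquinone F5. Na2S2O4 in THF/H2O reduces it to 2,5-dibromo-3,6-bis(2,3,5-tribromo-4-methoxyphenoxy)benzene-1,4-diol F6, and BBr3 in CH2Cl2 cleaves the two methyl ethers to give 16. No free 4-aryloxyphenol is then ever exposed to bromine.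

## Further compounds

F1 | step 5 | 2,3-dibromo-4-methoxyphenyl N-(tert-butyldimethylsilyl)-N-isopropylcarbamate | COc1ccc(OC(=O)N(C(C)C)[Si](C)(C)C(C)(C)C)c(Br)c1Br
F2 | step 5 | 2,3-dibromo-4-methoxyphenyl N-isopropylcarbamate | COc1ccc(OC(=O)NC(C)C)c(Br)c1Br
F3 | step 5 | 2,3-dibromo-4-methoxyphenol | COc1ccc(O)c(Br)c1Br
F4 | step 2 | (3-bromo-4-methoxyphenoxy)trimethylsilane | COc1ccc(O[Si](C)(C)C)cc1Br
F5 | step 8 | 2,5-dibromo-3,6-bis(2,3,5-tribromo-4-methoxyphenoxy)-1,4-benzoquinone | O=C1C(Br)=C(Oc2cc(Br)c(OC)c(Br)c2Br)C(=O)C(Br)=C1Oc1cc(Br)c(OC)c(Br)c1Br
F6 | step 8 | 2,5-dibromo-3,6-bis(2,3,5-tribromo-4-methoxyphenoxy)benzene-1,4-diol | Oc1c(Br)c(Oc2cc(Br)c(OC)c(Br)c2Br)c(O)c(Br)c1Oc1cc(Br)c(OC)c(Br)c1Br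
A1 | alternative 1 | dimethyl 2,2'-[(2,5-dibromo-3,6-dimethoxy-1,4-phenylene)bis(oxy)]diacrylate | COc1c(Br)c(OC(=C)C(=O)OC)c(OC)c(Br)c1OC(=C)C(=O)OC
A2 | alternative 1 | 2-(trimethylsilyloxy)buta-1,3-diene | C=CC(=C)O[Si](C)(C)C
A3 | alternative 1 | dimethyl 1,1'-[(2,5-dibromo-3,6-dimethoxy-1,4-phenylene)bis(oxy)]bis(4-oxocyclohexane-1-carboxylate) | COc1c(Br)c(OC2(CCC(=O)CC2)C(=O)OC)c(OC)c(Br)c1OC3(CCC(=O)CC3)C(=O)OC
A4 | alternative 2 | 2,3,5-tribromo-4-methoxyphenol | COc1c(Br)cc(O)c(Br)c1Br
A5 | alternative 2 | 2,5-difluoroterephthalaldehyde | O=Cc1cc(F)c(C=O)cc1F
A6 | alternative 2 | 2,5-bis(2,3,5-tribromo-4-methoxyphenoxy)terephthalaldehyde | O=Cc1cc(Oc2cc(Br)c(OC)c(Br)c2Br)c(C=O)cc1Oc1cc(Br)c(OC)c(Br)c1Br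
A7 | alternative 2 | 2,5-bis(2,3,5-tribromo-4-methoxyphenoxy)benzene-1,4-diol | Oc1cc(Oc2cc(Br)c(OC)c(Br)c2Br)c(O)cc1Oc3cc(Br)c(OC)c(Br)c3Br
A8 | alternative 3 | 3-(4-methoxyphenoxy)cyclobut-3-ene-1,2-dione | O=C1C=C(Oc2ccc(OC)cc2)C1=O
A9 | alternative 3 | 4-hydroxy-3-(4-methoxyphenoxy)-4-[(E)-2-(4-methoxyphenoxy)ethenyl]cyclobut-2-en-1-one (racemic) | O=C1C=C(Oc2ccc(OC)cc2)C1(O)/C=C/Oc1ccc(OC)cc1
A10 | alternative 3 | 2,5-bis(4-methoxyphenoxy)benzene-1,4-diol | Oc1cc(Oc2ccc(OC)cc2)c(O)cc1Oc3ccc(OC)cc3
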